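**Assumption:** the target has no stereocentre and its SMILES gives no configuration for the quinone–naphthalene axis, so the axis is treated as unspecified and no stereocontrol is needed.

**Retrosynthetic overview**
- Target ⇐ hydrogenolysis, then air oxidation, of a 2,2'-binaphthalene-1,1'-diol. Its upper 4-oxygen is a benzyl ether (masked quinone); its lower half carries OBn (future 7-OH) and a removable Br.
- Key disconnection: the two inner oxygenated rings (the future quinone ring and the 1-hydroxy-4-methoxy ring of the lower naphthalene) are built in one flask around the central C–C bond of penta-1,3-diyne by two chromium-carbene benzannulations.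
- Ring order: the two outer arene rings are bought (2-bromo-5-methylanisole; O-benzylvanillic acid). The upper inner ring closes first at the terminal alkyne, the lower inner ring second at the internal alkyne.
- The carbene complexes come from ArLi/Cr(CO)6 (upper, benzyloxy) and ArCOCl/Na2Cr(CO)5 (lower, methoxy); the diyne comes from 1,4-dichlorobut-2-yne.

**Route**

Step 1
Reactants: 1 1,4-dichlorobut-2-yne
Product: 3 penta-1,3-diyne, via sodium buta-1,3-diynide 2 (not isolated)
Conditions: NaNH2 (3.0 equiv), liq. NH3, −40 °C; then MeI (1.0 equiv), −60 → −33 °C; distil into cold THF and keep as a THF solution at −20 °C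
Reagents that add atoms: iodomethane, CI (sodium amide, [Na+].[NH2-], leaves sodium only in intermediate 2)
Why: Twofold dehydrochlorination of the propargylic dichloride by amide gives butadiyne, the third equivalent deprotonates it, and the sodium diynide is C-methylated by MeI (elimination then SN2 alkylation of an acetylide).

Step 2
Reactants: 4 1-bromo-2-methoxy-4-methylbenzene
Product: 7 tetramethylammonium pentacarbonyl(2-methoxy-4-methylbenzoyl)chromate, via aryllithium 5 (not isolated), via lithium acylchromate 6 (not isolated)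
Conditions: n-BuLi (1.05 equiv), Et2O, −78 → 0 °C; Cr(CO)6 (1.0 equiv), 0 °C → rt; evaporate; Me4NBr, degassed H2O, rt
Reagents that add atoms: chromium hexacarbonyl, [Cr].[C-]#[O+].[C-]#[O+].[C-]#[O+].[C-]#[O+].[C-]#[O+].[C-]#[O+]; tetramethylammonium bromide, C[N+](C)(C)C.[Br-] (n-butyllithium, [Li]CCCC, leaves lithium only in intermediates 5 and 6)
Why: Bromine–lithium exchange gives the aryllithium, which adds to a CO ligand of Cr(CO)6 (Fischer acylmetalate synthesis), and cation metathesis gives the storable ammonium salt.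

Step 3
Reactants: 7 tetramethylammonium pentacarbonyl(2-methoxy-4-methylbenzoyl)chromate
Product: 9 pentacarbonyl[(benzyloxy)(2-methoxy-4-methylphenyl)methylidene]chromium, via acetoxycarbene complex 8 (not isolated)
Conditions: AcBr (1.05 equiv), CH2Cl2, −40 °C, 1 h; BnOH (1.5 equiv), −40 → 0 °C; SiO2
Reagents that add atoms: benzyl alcohol, OCc1ccccc1 (acetyl bromide, CC(=O)Br, leaves atoms only in intermediate 8)
Why: O-acylation of the acylchromate gives a strongly electrophilic acyloxycarbene whose acetate is displaced by benzyl alcohol at the carbene carbon (addition–elimination alkoxy exchange on a Fischer carbene), so the carbene oxygen carries a group that hydrogenolysis can remove later.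

Step 4
Reactants: 10 4-(benzyloxy)-3-methoxybenzoic acid
Product: 11 4-(benzyloxy)-2-bromo-5-methoxybenzoic acid
Conditions: Br2 (1.05 equiv), NaOAc (1.2 equiv), AcOH, 15–20 °C
Reagents that add atoms: bromine, BrBr
Why: Electrophilic aromatic bromination goes para to the methoxy group as with veratric acid, and this bromine blocks the ortho carbon at which the later benzannulation would otherwise close.

Step 5
Reactants: 11 4-(benzyloxy)-2-bromo-5-methoxybenzoic acid
Product: 14 pentacarbonyl{[4-(benzyloxy)-2-bromo-5-methoxyphenyl](methoxy)methylidene}chromium, via acid chloride 12 (not isolated), via sodium acylchromate 13 (not isolated)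
Conditions: (COCl)2, cat. DMF, CH2Cl2, 0 °C → rt, evaporate; add to Na2Cr(CO)5 [from Cr(CO)6 (1.05 equiv) and NaC10H8 (2.0 equiv), THF, −78 °C], −78 → 0 °C; evaporate; Me3OBF4, CH2Cl2, 0 °C
Reagents that add atoms: chromium hexacarbonyl, [Cr].[C-]#[O+].[C-]#[O+].[C-]#[O+].[C-]#[O+].[C-]#[O+].[C-]#[O+]; trimethyloxonium tetrafluoroborate, C[O+](C)C.F[B-](F)(F)F (oxalyl chloride, O=C(Cl)C(=O)Cl, leaves chlorine only in intermediate 12; sodium naphthalenide, [Na].c1ccc2ccccc2c1, leaves sodium only in intermediate 13)
Why: Acylation of the pentacarbonylchromate dianion by the acid chloride followed by O-methylation with a Meerwein salt (Semmelhack–Hegedus carbene synthesis) avoids an ortho-bromoaryllithium, which would collapse to an aryne.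

Step 6
Reactants: 9 pentacarbonyl[(benzyloxy)(2-methoxy-4-methylphenyl)methylidene]chromium; 3 penta-1,3-diyne; 14 pentacarbonyl{[4-(benzyloxy)-2-bromo-5-methoxyphenyl](methoxy)methylidene}chromium
Product: 16 4-(benzyloxy)-2-[7-(benzyloxy)-5-bromo-1-hydroxy-4,8-dimethoxy-3-methylnaphthalen-2-yl]-5-methoxy-7-methylnaphthalen-1-ol, via alkynylnaphthol 15 (not isolated)
Conditions: 9 (1.05 equiv), 3 (1.0 equiv), THF (0.05 M), sealed tube, Ar, 40 °C, 6 h; then 14 (1.3 equiv), 65 °C, 18 h; then MeCN, CO (1 atm), 40 °C, 1 h; SiO2 with degassed eluent under Ar, use at once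
Reagents that add atoms: none
Why: Proposed new method: two Dötz benzannulations with two different carbene complexes run in one flask on an unsymmetrical 1,3-diyne, the closest known chemistry being the Dötz benzannulation and the double benzannulation of 1,3-butadiynes to biaryls; the ortho-methoxyaryl complex 9 loses CO easily through chelation and reacts first at the unhindered terminal alkyne with the propynyl group placed next to the new hydroxyl, and complex 14 then reacts at the remaining aryl–methyl alkyne with the bulkier aryl group next to the new hydroxyl and methyl next to the methoxy carbon, its ring closing at the only free ortho carbon because the other bears bromine.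

Step 7
Reactants: 16 4-(benzyloxy)-2-[7-(benzyloxy)-5-bromo-1-hydroxy-4,8-dimethoxy-3-methylnaphthalen-2-yl]-5-methoxy-7-methylnaphthalen-1-ol
Product: 18 Burmanin C, 2-(1,7-dihydroxy-4,8-dimethoxy-3-methylnaphthalen-2-yl)-5-methoxy-7-methylnaphthalene-1,4-dione, via naphthalene-1,4-diol 17 (not isolated)
Conditions: H2 (1 atm), 10% Pd/C, NaOAc (1.5 equiv), EtOAc/MeOH 1:1, rt, 4 h; filter; then air, rt, 2 h
Reagents that add atoms: none
Why: Pd-catalysed hydrogenolysis cleaves both benzyl ethers and the aryl C–Br bond, and the freed 1,4-naphthalenediol autoxidises in air to the quinone while the 4-methoxy-1-naphthol half cannot become a quinone without losing its O-methyl group and stays reduced; no stereocentre is formed.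

**Compound list**
1 | 1,4-dichlorobut-2-yne | ClCC#CCCl | starting material
2 | sodium buta-1,3-diynide | [Na+].[C-]#CC#C | intermediate (not isolated)
3 | penta-1,3-diyne | CC#CC#C | intermediate
4 | 1-bromo-2-methoxy-4-methylbenzene | COc1cc(C)ccc1Br | starting material
5 | (2-methoxy-4-methylphenyl)lithium | [Li]c1ccc(C)cc1OC | intermediate (not isolated)
6 | lithium pentacarbonyl(2-methoxy-4-methylbenzoyl)chromate | [Li+].[O-]C(c1ccc(C)cc1OC)=[Cr].[C-]#[O+].[C-]#[O+].[C-]#[O+].[C-]#[O+].[C-]#[O+] | intermediate (not isolated)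
7 | tetramethylammonium pentacarbonyl(2-methoxy-4-methylbenzoyl)chromate | C[N+](C)(C)C.[O-]C(c1ccc(C)cc1OC)=[Cr].[C-]#[O+].[C-]#[O+].[C-]#[O+].[C-]#[O+].[C-]#[O+] | intermediate
8 | pentacarbonyl[(acetyloxy)(2-methoxy-4-methylphenyl)methylidene]chromium | CC(=O)OC(c1ccc(C)cc1OC)=[Cr].[C-]#[O+].[C-]#[O+].[C-]#[O+].[C-]#[O+].[C-]#[O+] | intermediate (not isolated)
9 | pentacarbonyl[(benzyloxy)(2-methoxy-4-methylphenyl)methylidene]chromium | COc1cc(C)ccc1C(OCc1ccccc1)=[Cr].[C-]#[O+].[C-]#[O+].[C-]#[O+].[C-]#[O+].[C-]#[O+] | intermediate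
10 | 4-(benzyloxy)-3-methoxybenzoic acid | COc1cc(C(=O)O)ccc1OCc1ccccc1 | starting material
11 | 4-(benzyloxy)-2-bromo-5-methoxybenzoic acid | COc1cc(C(=O)O)c(Br)cc1OCc1ccccc1 | intermediate
12 | 4-(benzyloxy)-2-bromo-5-methoxybenzoyl chloride | COc1cc(C(Cl)=O)c(Br)cc1OCc1ccccc1 | intermediate (not isolated)
13 | sodium pentacarbonyl[4-(benzyloxy)-2-bromo-5-methoxybenzoyl]chromate | [Na+].[O-]C(c1cc(OC)c(OCc2ccccc2)cc1Br)=[Cr].[C-]#[O+].[C-]#[O+].[C-]#[O+].[C-]#[O+].[C-]#[O+] | intermediate (not isolated)
14 | pentacarbonyl{[4-(benzyloxy)-2-bromo-5-methoxyphenyl](methoxy)methylidene}chromium | COC(c1cc(OC)c(OCc2ccccc2)cc1Br)=[Cr].[C-]#[O+].[C-]#[O+].[C-]#[O+].[C-]#[O+].[C-]#[O+] | intermediate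
15 | 4-(benzyloxy)-5-methoxy-7-methyl-2-(prop-1-yn-1-yl)naphthalen-1-ol | CC#Cc1cc(OCc2ccccc2)c2c(OC)cc(C)cc2c1O | intermediate (not isolated)
16 | 4-(benzyloxy)-2-[7-(benzyloxy)-5-bromo-1-hydroxy-4,8-dimethoxy-3-methylnaphthalen-2-yl]-5-methoxy-7-methylnaphthalen-1-ol | COc1cc(C)cc2c(O)c(-c3c(C)c(OC)c4c(Br)cc(OCc5ccccc5)c(OC)c4c3O)cc(OCc3ccccc3)c12 | intermediate
17 | 2-(1,7-dihydroxy-4,8-dimethoxy-3-methylnaphthalen-2-yl)-5-methoxy-7-methylnaphthalene-1,4-diol | COc1cc(C)cc2c(O)c(-c3c(C)c(OC)c4ccc(O)c(OC)c4c3O)cc(O)c12 | intermediate (not isolated)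
18 | Burmanin C | COc1cc(C)cc2c1C(=O)C=C(c1c(C)c(OC)c3ccc(O)c(OC)c3c1O)C2=O | target

**Step count**
Total steps: 7. Longest linear sequence: 4 steps (steps 2, 3, 6, 7 from compound 4; equally steps 4, 5, 6, 7 from compound 10).

**Three steps most likely to fail, with fallbacks**

1. Step 6. Three things can go wrong: the free ortho-alkynylnaphthol 15 may cyclise to a naphthofuran, the hindered second annulation may stall, or the diyne may oligomerise.
Fallback: the two rings are made in separate flasks and the alkyne is brought in by cross-coupling; the fallback sets out from 14 and returns at 16.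
Carbene 14 is heated with 1-(trimethylsilyl)prop-1-yne (THF, 65 °C), silicon as the larger alkyne substituent ending next to the hydroxyl, to give 7-(benzyloxy)-5-bromo-4,8-dimethoxy-3-methyl-2-(trimethylsilyl)naphthalen-1-ol F1.
Ipso-iododesilylation with ICl (CH2Cl2, −78 °C) gives 7-(benzyloxy)-5-bromo-2-iodo-4,8-dimethoxy-3-methylnaphthalen-1-ol F2.
Stille coupling with tributyl(ethynyl)stannane (Pd(PPh3)4, toluene, 60 °C; C–I reacts before C–Br) gives 7-(benzyloxy)-5-bromo-2-ethynyl-4,8-dimethoxy-3-methylnaphthalen-1-ol F3.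
A single benzannulation of the terminal alkyne of F3 with carbene 9 (THF, 45 °C) then gives 16.

2. Step 5. The strongly reducing chromate dianion, or traces of naphthalenide, may attack the aryl bromide.
Fallback: an organomagnesium route that uses no dianion; it sets out from 11 and returns at 14.
Decarboxylative iodination of 11 (I2, K3PO4, MeCN, 100 °C) gives 1-(benzyloxy)-5-bromo-4-iodo-2-methoxybenzene F4.
Iodine–magnesium exchange (i-PrMgCl·LiCl, THF, −20 °C, where the ortho-bromoaryl Grignard does not eliminate) gives [4-(benzyloxy)-2-bromo-5-methoxyphenyl]magnesium chloride F5.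
Addition to Cr(CO)6 (THF, 0 °C → rt) gives chloromagnesium pentacarbonyl[4-(benzyloxy)-2-bromo-5-methoxybenzoyl]chromate F6, and O-methylation with Me3OBF4 gives 14.

3. Step 7. Hydrodebromination may be incomplete, or the electron-rich lower naphthol may be damaged during the combined hydrogenolysis and aeration.
Fallback: the reductions are separated and no hydrogenation is used; it sets out from 16 and returns at 17.
Radical debromination (Bu3SnH, AIBN, toluene, 80 °C) gives 4-(benzyloxy)-2-[7-(benzyloxy)-1-hydroxy-4,8-dimethoxy-3-methylnaphthalen-2-yl]-5-methoxy-7-methylnaphthalen-1-ol F7.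
Debenzylation with BCl3 and pentamethylbenzene (CH2Cl2, −78 °C; methyl ethers survive) gives 17, which is aerated as in step 7.

**Further compounds**
F1 | step 6 | 7-(benzyloxy)-5-bromo-4,8-dimethoxy-3-methyl-2-(trimethylsilyl)naphthalen-1-ol | Oc1c([Si](C)(C)C)c(C)c(OC)c2c(Br)cc(OCc3ccccc3)c(OC)c12
F2 | step 6 | 7-(benzyloxy)-5-bromo-2-iodo-4,8-dimethoxy-3-methylnaphthalen-1-ol | Oc1c(I)c(C)c(OC)c2c(Br)cc(OCc3ccccc3)c(OC)c12
F3 | step 6 | 7-(benzyloxy)-5-bromo-2-ethynyl-4,8-dimethoxy-3-methylnaphthalen-1-ol | Oc1c(C#C)c(C)c(OC)c2c(Br)cc(OCc3ccccc3)c(OC)c12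
F4 | step 5 | 1-(benzyloxy)-5-bromo-4-iodo-2-methoxybenzene | COc1cc(I)c(Br)cc1OCc1ccccc1
F5 | step 5 | [4-(benzyloxy)-2-bromo-5-methoxyphenyl]magnesium chloride | COc1cc([Mg]Cl)c(Br)cc1OCc1ccccc1
F6 | step 5 | chloromagnesium pentacarbonyl[4-(benzyloxy)-2-bromo-5-methoxybenzoyl]chromate | Cl[Mg+].[O-]C(c1cc(OC)c(OCc2ccccc2)cc1Br)=[Cr].[C-]#[O+].[C-]#[O+].[C-]#[O+].[C-]#[O+].[C-]#[O+]
F7 | step 7 | 4-(benzyloxy)-2-[7-(benzyloxy)-1-hydroxy-4,8-dimethoxy-3-methylnaphthalen-2-yl]-5-methoxy-7-methylnaphthalen-1-ol | COc1cc(C)cc2c(O)c(-c3c(C)c(OC)c4ccc(OCc5ccccc5)c(OC)c4c3O)cc(OCc3ccccc3)c12
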